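**Overview**

- Retrosynthesis: the target is cut first at the bridging CH2 (bonds arene C7–CH2 and CH2–pyranone C3), then at O1–C2 and C3–C3a of the dihydrofuran, which leads back to phlorisobutyrophenone and isoprene monoxide. The pyranone is cut at its lactone O1–C2 bond and at C5–C6.
- Forward: arene ring A is bought as phloroglucinol and acylated, dihydrofuran ring B is closed on it in the key step, pyranone ring C is made separately by enol-lactonisation, and the two halves are joined last through the one-carbon bridge.
- Enabling feature: ring B (O1, C2, C3, C3a, C7a) with its isopropenyl group is one isoprene C5 unit. Its CH2 (C3) sits on arene carbon C3a and its methine (C2) on oxygen O1 at C7a, para to the isobutyryl-bearing C5. This is the adjacent C,O-bis-allylation pattern that 2-methyl-2-vinyloxirane can deliver through two successive π-allylpalladium intermediates.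
- Stereochemistry: the only stereocentre, C2 (R), is set in the ring closure of the key step by a chiral diphosphine on palladium; the later steps are neutral or mildly basic and do not touch it.

Key step: step 2

Assumption: the (R,R)-enantiomer of the diphosphine is taken to give the R configuration at C2. The sense is to be checked on the first batch of 6 by chiroptical comparison with known (R)-2-isopropenyl-2,3-dihydrobenzofurans; if it is reversed, the (S,S)-ligand is used with no other change.

**Route**

Step 1
Reactants: 1 phloroglucinol; 2 isobutyryl chloride
Product: 3 2-methyl-1-(2,4,6-trihydroxyphenyl)propan-1-one (phlorisobutyrophenone)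
Conditions: AlCl3 (3.5 equiv), PhNO2/CH2Cl2, 0 to 45 °C; then 1 M HCl
Reagents that add atoms: none
Why: Friedel–Crafts C-acylation of a highly activated arene, in which complexation of the first aryl ketone to AlCl3 deactivates the ring so that mono-acylation should prevail, and any aryl ester formed should rearrange to the ketone under the same Lewis acid (Fries rearrangement).

Step 2
Reactants: 3 phlorisobutyrophenone; 4 racemic isoprene monoxide
Product: 6 1-[(2R)-4,6-dihydroxy-2-(prop-1-en-2-yl)-2,3-dihydro-1-benzofuran-5-yl]-2-methylpropan-1-one, via allylic alcohol 5 (not isolated)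
Conditions: Pd2(dba)3·CHCl3 (2.5 mol %), N,N′-[(1R,2R)-cyclohexane-1,2-diyl]bis[2-(diphenylphosphanyl)benzamide] (7.5 mol %), 3 (1.3 equiv), degassed THF, 25 °C, 4 added over 6 h; then dilution with THF, Et3B (0.3 equiv), 45 °C
Reagents that add atoms: none
Why: Proposed new method: zerovalent palladium opens racemic 4 (whose stereocentre is lost) to an alkoxide-bearing π-allyl complex that is protonated by the acidic triol 3 and attacked through carbon at its unsubstituted CH2 terminus, forming the bond that becomes C3–C3a in allylic alcohol 5, while any aryl allyl ether from O-attack is re-ionised and funnelled to the irreversible C-allyl product; Et3B then activates the allylic hydroxyl of 5 for a second ionisation to a 2-methyl π-allyl complex carrying the arylmethyl group on one terminus. The closest known reaction types are the Tsuji–Trost 1,4-addition of soft carbon nucleophiles to vinyl epoxides, the palladium/Et3B C-allylation of benzene polyols with allylic alcohols and the asymmetric intramolecular allylic etherification of ortho-(4-carbonyloxy-3-methylbut-2-enyl)phenols, which have not been combined in one pot on an unprotected acylphloroglucinol. Ring B closes by 5-exo attack of the phenolic oxygen on the substituted allyl terminus (O1–C2 bond), the only mode that leads to a five-membered ring. The C2 stereocentre is set in this attack by the chiral pocket of the (R,R)-diphosphine, which selects between π-allyl diastereomers that interconvert rapidly by π–σ–π exchange at the CH2 terminus, so that E and Z isomers of 5 converge. The step needs C- over O-allylation and mono- over bis-allylation in the first stage (secured by the reversibility of O-allylation, the excess of 3, the slow addition of 4 and the single ionisable site of the epoxide, which fixes the orientation of the C5 unit) and closure through the 4-OH instead of the 2-OH in the second stage, which is secured because the hydroxyl para to the ketone is the most acidic and is not held in the hydrogen bond to the carbonyl.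

Step 3
Reactants: 7 ethyl 3-oxopentanoate; 8 N-methoxy-N-methylpropanamide
Product: 9 ethyl 4-methyl-3,5-dioxoheptanoate (racemic)
Conditions: LiN(i-Pr)2 (2.2 equiv), THF, −78 to 0 °C; 8, −78 to 0 °C; then 1 M HCl
Reagents that add atoms: none
Why: γ-Acylation of a β-keto ester 1,3-dianion, which reacts at its more basic γ-carbon, with an N-methoxy-N-methylamide whose chelated tetrahedral adduct should not collapse until the acidic quench, so that the acidic tricarbonyl product never meets the dianion.

Step 4
Reactants: 9 ethyl 4-methyl-3,5-dioxoheptanoate
Product: 10 6-ethyl-4-hydroxy-5-methyl-2H-pyran-2-one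
Conditions: DBU (1.5 equiv), toluene, 110 °C; then 1 M HCl
Reagents that add atoms: none
Why: Base-mediated enol-lactonisation (intramolecular transesterification) of a 3,5-dioxo ester, the standard entry to 4-hydroxy-2-pyranones, driven by loss of ethanol and the conjugation of the pyranone, with the stereocentre of 9 disappearing on enolisation.

Step 5
Reactants: 10 6-ethyl-4-hydroxy-5-methyl-2H-pyran-2-one; 11 N,N-dimethylmethaniminium iodide (Eschenmoser's salt)
Product: 12 3-[(dimethylamino)methyl]-6-ethyl-4-hydroxy-5-methyl-2H-pyran-2-one
Conditions: MeCN, 0 °C to rt; then NaHCO3 (1.0 equiv), H2O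
Reagents that add atoms: none
Why: Mannich reaction of a preformed iminium salt at C3, the only nucleophilic carbon of the 4-hydroxy-2-pyranone, in which the product stays N-protonated until work-up and so should not lose the amine prematurely.

Step 6
Reactants: 6 (R)-dihydrobenzofuran acylphloroglucinol; 12 pyranone Mannich base
Product: 14 3-{[(2R)-4,6-dihydroxy-5-(2-methylpropanoyl)-2-(prop-1-en-2-yl)-2,3-dihydro-1-benzofuran-7-yl]methyl}-6-ethyl-4-hydroxy-5-methyl-2H-pyran-2-one (CNP0206652.1), via methylidenepyrandione 13 (not isolated)
Conditions: 1,4-dioxane, 80 °C, N2 sweep, 12 (1.5 equiv) added in portions; then 5% aq. citric acid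
Reagents that add atoms: none
Why: E1cB loss of dimethylamine from the zwitterionic Mannich base should give the doubly activated Michael acceptor 13, which is captured by conjugate addition (Friedel–Crafts-type C-alkylation) of C7, the only unsubstituted arene carbon of 6, a known way of forming methylene-bridged acylphloroglucinol–pyranone dimers, and the neutral medium should leave the C2 stereocentre and the isopropenyl group untouched.

**Compound list**

1 | benzene-1,3,5-triol (phloroglucinol) | Oc1cc(O)cc(O)c1 | starting material
2 | 2-methylpropanoyl chloride (isobutyryl chloride) | CC(C)C(Cl)=O | starting material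
3 | 2-methyl-1-(2,4,6-trihydroxyphenyl)propan-1-one (phlorisobutyrophenone) | CC(C)C(=O)c1c(O)cc(O)cc1O | intermediate
4 | racemic 2-ethenyl-2-methyloxirane (isoprene monoxide) | CC1(C=C)CO1 | starting material
5 | 1-{2,4,6-trihydroxy-3-[(2E)-4-hydroxy-3-methylbut-2-en-1-yl]phenyl}-2-methylpropan-1-one | CC(C)C(=O)c1c(O)cc(O)c(C/C=C(\C)CO)c1O | intermediate
6 | 1-[(2R)-4,6-dihydroxy-2-(prop-1-en-2-yl)-2,3-dihydro-1-benzofuran-5-yl]-2-methylpropan-1-one | C=C(C)[C@H]1Cc2c(O)c(C(=O)C(C)C)c(O)cc2O1 | intermediate
7 | ethyl 3-oxopentanoate | CCC(=O)CC(=O)OCC | starting material
8 | N-methoxy-N-methylpropanamide | CCC(=O)N(C)OC | starting material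
9 | ethyl 4-methyl-3,5-dioxoheptanoate (racemic) | CCC(=O)C(C)C(=O)CC(=O)OCC | intermediate
10 | 6-ethyl-4-hydroxy-5-methyl-2H-pyran-2-one | CCc1oc(=O)cc(O)c1C | intermediate
11 | N,N-dimethylmethaniminium iodide (Eschenmoser's salt) | C=[N+](C)C.[I-] | starting material
12 | 3-[(dimethylamino)methyl]-6-ethyl-4-hydroxy-5-methyl-2H-pyran-2-one | CCc1oc(=O)c(CN(C)C)c(O)c1C | intermediate
13 | 6-ethyl-5-methyl-3-methylidene-2H-pyran-2,4(3H)-dione | C=C1C(=O)C(C)=C(CC)OC1=O | intermediate
14 | 3-{[(2R)-4,6-dihydroxy-5-(2-methylpropanoyl)-2-(prop-1-en-2-yl)-2,3-dihydro-1-benzofuran-7-yl]methyl}-6-ethyl-4-hydroxy-5-methyl-2H-pyran-2-one (CNP0206652.1) | C=C(C)[C@H]1Cc2c(O)c(C(=O)C(C)C)c(O)c(Cc3c(O)c(C)c(CC)oc3=O)c2O1 | target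

**Step count and risks**

Total step count: 6. Longest linear sequence: 4 steps (7 to 14 through steps 3, 4, 5 and 6).

Steps most likely to fail:

1. Step 2 (proposed new method). Several processes may go wrong:
   - the second ionisation may stall at the allylic alcohol;
   - the second π-allyl complex may be intercepted intermolecularly by the excess of 3;
   - the ring may close through the 2-OH or with poor enantioface selection;
   - the product, itself an allylic aryl ether, may be slowly re-ionised by residual zerovalent palladium with erosion of enantiopurity, so the reaction should be stopped at full conversion and the metal scavenged.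

   Fallback, from 3 back to 6, by known chemistry: 3 would be C-alkylated in cold aqueous KOH with (E)-1,4-dibromo-2-methylbut-2-ene at its less hindered bromomethyl group to the allylic bromide 1-{3-[(2E)-4-bromo-3-methylbut-2-en-1-yl]-2,4,6-trihydroxyphenyl}-2-methylpropan-1-one F1. Under the same base F1 should close by internal SN2′ O-alkylation (Nickl-type benzofuran annulation, the classical entry to 2-isopropenyl-2,3-dihydrobenzofurans) to racemic 1-[4,6-dihydroxy-2-(prop-1-en-2-yl)-2,3-dihydro-1-benzofuran-5-yl]-2-methylpropan-1-one F2. F2 would then be resolved by preparative chromatography on a cellulose-carbamate chiral stationary phase, the R enantiomer being 6. Stereochemistry then comes from resolution instead of catalysis.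

2. Step 6. The methylidenepyrandione may be consumed by the pyranone half itself (ipso attack of a second molecule of 12 followed by deaminomethylation, giving the methylene-bis-pyranone), by re-addition of dimethylamine, or by hetero-Diels–Alder addition to the isopropenyl group, faster than by attack of C7.

   Fallback, from 6 to 14, with the roles reversed: 6 would undergo a classical phenolic Mannich reaction at C7 with aqueous formaldehyde and dimethylamine in ethanol to give 1-[(2R)-7-[(dimethylamino)methyl]-4,6-dihydroxy-2-(prop-1-en-2-yl)-2,3-dihydro-1-benzofuran-5-yl]-2-methylpropan-1-one F3. Heating F3 with pyranone 10 in dioxane should expel dimethylamine to the ortho-quinone methide (2R)-4-hydroxy-7-methylidene-5-(2-methylpropanoyl)-2-(prop-1-en-2-yl)-2,3-dihydro-1-benzofuran-6(7H)-one F4, which 10 should capture through its C3 to give 14. No electrophilic pyranone is present in this variant, so the bis-pyranone pathway is closed, and 12 is not needed.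

3. Step 3. Proton transfer between product-derived species and the dianion, competing O-acylation, or retro-Claisen cleavage of the tricarbonyl compound on work-up may hold conversion down.

   Fallback, from 7 back to 9: the same dianion of 7 would be added to propanal at −78 °C (γ-aldol addition, irreversible and free of the proton-transfer problem) to give ethyl 5-hydroxy-4-methyl-3-oxoheptanoate F5 as a diastereomer mixture. Its secondary alcohol would be oxidised with Dess–Martin periodinane to 9; the diastereomer mixture is of no consequence because both stereocentres are lost by step 4.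

**Further compounds**

F1 | step 2 | 1-{3-[(2E)-4-bromo-3-methylbut-2-en-1-yl]-2,4,6-trihydroxyphenyl}-2-methylpropan-1-one | CC(C)C(=O)c1c(O)cc(O)c(C/C=C(\C)CBr)c1O
F2 | step 2 | racemic 1-[4,6-dihydroxy-2-(prop-1-en-2-yl)-2,3-dihydro-1-benzofuran-5-yl]-2-methylpropan-1-one | C=C(C)C1Cc2c(O)c(C(=O)C(C)C)c(O)cc2O1
F3 | step 6 | 1-[(2R)-7-[(dimethylamino)methyl]-4,6-dihydroxy-2-(prop-1-en-2-yl)-2,3-dihydro-1-benzofuran-5-yl]-2-methylpropan-1-one | C=C(C)[C@H]1Cc2c(O)c(C(=O)C(C)C)c(O)c(CN(C)C)c2O1
F4 | step 6 | (2R)-4-hydroxy-7-methylidene-5-(2-methylpropanoyl)-2-(prop-1-en-2-yl)-2,3-dihydro-1-benzofuran-6(7H)-one | C=C(C)[C@H]1CC2=C(O1)C(=C)C(=O)C(C(=O)C(C)C)=C2O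
F5 | step 3 | ethyl 5-hydroxy-4-methyl-3-oxoheptanoate (diastereomer mixture) | CCC(O)C(C)C(=O)CC(=O)OCC
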